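## Retrosynthetic overview
1. The last step is acid removal of two MOM ethers and one tert-butyl carbonate from the fully protected (3R)-isoflavan.
2. The key disconnection is O1–C2. Ring C is the only ring that is built (rings A and B are bought as arenes). It is closed last by an enantioselective anti-Markovnikov 6-endo hydroetherification of a 2-(2-arylallyl)phenol, and the hydrogen atom transfer that ends this step sets C3.
3. C3–C4 comes from a 1-arylvinyl metal (Shapiro reaction of the ring B acetophenone) adding to a ring A ortho-quinone methide made from 2,4-dihydroxybenzaldehyde. This addition frees only the O1–H phenol.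
4. Ring B comes from gallacetophenone. 4-O-Prenylation followed by aromatic Claisen rearrangement places the 1,1-dimethylallyl group at C5'. Chelation of the 2-OH then allows MOM on O3'/O4' and methyl on O2'.

Assumption: the sense of induction of the new thiol catalyst T cannot be predicted. Both antipodes can be made from commercial (R)- or (S)-NOBIN, and the antipode that gives 3R is used. Making T is not counted in the route.

T = 1-[3,5-bis(trifluoromethyl)phenyl]-3-(2'-sulfanyl-1,1'-binaphthalen-2-yl)urea.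

Abbreviation: Ar = 2-methoxy-3,4-bis(methoxymethoxy)-5-(2-methylbut-3-en-2-yl)phenyl.

## Route

Step 1
Reactants: 1 gallacetophenone (1-(2,3,4-trihydroxyphenyl)ethanone); 2 prenyl bromide
Product: 3 1-[2,3-dihydroxy-4-(3-methylbut-2-en-1-yloxy)phenyl]ethanone
Conditions: KHCO3 (1.1 equiv), prenyl bromide (1.05 equiv), DMF, N2, 40 °C
Reagents that add atoms: prenyl bromide CC(C)=CCBr
Why: Williamson ether synthesis in which the weak base ionises only the 4-OH (para to the acetyl group and the most acidic), while the 2-OH is hydrogen-bonded to the ketone and the 3-OH is less acidic.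

Step 2
Reactants: 3 1-[2,3-dihydroxy-4-(3-methylbut-2-en-1-yloxy)phenyl]ethanone
Product: 5 1-[2,3,4-trihydroxy-5-(2-methylbut-3-en-2-yl)phenyl]ethanone, via Claisen dienone 4 (not isolated)
Conditions: PhNEt2, Ar, sealed tube, 190 °C, 3 h
Reagents that add atoms: none
Why: Aromatic Claisen rearrangement, where C5 is the only free ortho position, the allyl inversion of the [3,3] shift gives the 1,1-dimethylallyl group, the para position is blocked, and the basic solvent suppresses acid-catalysed cyclisation to a dihydrobenzofuran.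

Step 3
Reactants: 5 1-[2,3,4-trihydroxy-5-(2-methylbut-3-en-2-yl)phenyl]ethanone; 6 chloromethyl methyl ether; 7 iodomethane
Product: 9 1-[2-methoxy-3,4-bis(methoxymethoxy)-5-(2-methylbut-3-en-2-yl)phenyl]ethanone, via chelated bis-MOM phenol 8 (not isolated)
Conditions: K2CO3 (4 equiv), MOMCl (2.1 equiv), acetone, N2, 0 °C to rt; then CH3I (3 equiv), reflux
Reagents that add atoms: chloromethyl methyl ether COCCl; iodomethane CI
Why: Sequential Williamson O-alkylation in one pot, in which the free 3- and 4-OH groups take up MOM at room temperature and the ketone-chelated 2-OH reacts only on heating with excess iodomethane, fixing the 2'-OMe pattern.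

Step 4
Reactants: 9 1-[2-methoxy-3,4-bis(methoxymethoxy)-5-(2-methylbut-3-en-2-yl)phenyl]ethanone; 10 2,4,6-triisopropylbenzenesulfonohydrazide
Product: 11 N'-[(1E)-1-Ar-ethylidene]-2,4,6-triisopropylbenzenesulfonohydrazide
Conditions: TrisNHNH2 (1.05 equiv), PPTS (2 mol%), MeOH/THF, rt
Reagents that add atoms: 2,4,6-triisopropylbenzenesulfonohydrazide CC(C)c1cc(C(C)C)c(S(=O)(=O)NN)c(C(C)C)c1
Why: Hydrazone condensation gives the E isomer, which holds the sulfonamide nitrogen syn to the methyl group as the Shapiro reaction needs, and the near-neutral conditions leave the MOM ethers intact.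

Step 5
Reactants: 12 2,4-dihydroxybenzaldehyde; 13 di-tert-butyl dicarbonate
Product: 14 di-tert-butyl 4-formyl-1,3-phenylene bis(carbonate)
Conditions: Boc2O (2.2 equiv), DMAP (5 mol%), i-Pr2NEt (20 mol%), THF, 0 °C to rt
Reagents that add atoms: di-tert-butyl dicarbonate CC(C)(C)OC(=O)OC(=O)OC(C)(C)C
Why: DMAP-catalysed O-acylation converts both phenols into tert-butyl carbonates.

Step 6
Reactants: 14 di-tert-butyl 4-formyl-1,3-phenylene bis(carbonate)
Product: 15 di-tert-butyl 4-(hydroxymethyl)-1,3-phenylene bis(carbonate)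
Conditions: BH3·THF (1.0 equiv), THF, 0 °C; pH 7 buffer
Reagents that add atoms: none
Why: Chemoselective borane reduction of the aldehyde proceeds through a non-basic boron alkoxide, so the carbonate does not migrate and no quinone methide forms too early.

Step 7
Reactants: 11 N'-[(1E)-1-Ar-ethylidene]-2,4,6-triisopropylbenzenesulfonohydrazide; 15 di-tert-butyl 4-(hydroxymethyl)-1,3-phenylene bis(carbonate)
Product: 19 tert-butyl 3-hydroxy-4-(2-Ar-prop-2-en-1-yl)phenyl carbonate, via vinyllithium 16 (not isolated), via vinylmagnesium bromide 17 (not isolated), via ortho-quinone methide 18 (not isolated)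
Conditions: 11, n-BuLi (2.1 equiv), THF, −78 to 0 °C; MgBr2·OEt2 (1.1 equiv), −78 °C; add 15 pre-treated with t-BuMgCl (1.0 equiv), THF, −78 °C; warm to rt; aq NH4Cl; chromatography on Et3N-buffered silica
Reagents that add atoms: none
Why: The Shapiro reaction gives the 1-arylvinyl anion, the magnesium alkoxide of 15 passes its ortho Boc group to the benzylic oxygen and eliminates to the ortho-quinone methide, and 1,4-conjugate addition of the vinyl Grignard reagent rearomatises ring A, forms C3–C4 and frees only the O1–H phenol.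

Step 8
Reactants: 19 tert-butyl 3-hydroxy-4-(2-Ar-prop-2-en-1-yl)phenyl carbonate
Product: 21 tert-butyl (3R)-3-Ar-3,4-dihydro-2H-chromen-7-yl carbonate, via chroman-3-yl radical 20 (not isolated)
Conditions: 3,6-di-tert-butyl-9-mesityl-10-phenylacridinium tetrafluoroborate (2.5 mol%), thiol T (10 mol%, antipode that gives 3R), 2,6-lutidine (10 mol%), PhCF3/CH2Cl2 (0.05 M), Ar, 450 nm LED, −20 °C
Reagents that add atoms: none
Why: Proposed new method: the excited acridinium oxidises the electron-rich ring B styrene to its radical cation, the neighbouring phenol adds to the terminal carbon (6-endo, anti-Markovnikov) to form O1–C2, and proton loss to lutidine leaves the planar tertiary benzylic radical 20; the axially chiral arenethiol T, docked through its urea N–H bonds on the C7 carbonate carbonyl that marks the O1 edge of the chroman, then gives its weak S–H hydrogen (about 79 kcal/mol, so the transfer is irreversible) to one face and sets C3 as R, after which the acridine radical and lutidinium return the thiyl radical to T, and any phenoxyl radical formed off-cycle is repaired by the same thiol; the closest known reaction types are the racemic acridinium/arenethiol anti-Markovnikov hydroetherification of alkenols and enantioselective hydrogen atom transfer from chiral thiols in radical hydroamination and deracemisation, neither shown for a phenol nucleophile or for a C–O ring closure whose stereocentre is set by the hydrogen atom transfer.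

Step 9
Reactants: 21 tert-butyl (3R)-3-Ar-3,4-dihydro-2H-chromen-7-yl carbonate
Product: 22 (3R)-3-[3,4-dihydroxy-2-methoxy-5-(2-methylbut-3-en-2-yl)phenyl]-3,4-dihydro-2H-chromen-7-ol (target)
Conditions: HCl (2 M, from AcCl/MeOH), MeOH, Ar, 35 °C
Reagents that add atoms: none
Why: Acid-catalysed acetal exchange removes both MOM groups and acidolysis removes the tert-butyl carbonate in one operation, while methanol traps the cations, the monosubstituted alkene is not protonated at this acidity and temperature, and the C3–H stereocentre is not labile.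

## Compound list
1 | gallacetophenone, 1-(2,3,4-trihydroxyphenyl)ethanone | CC(=O)c1ccc(O)c(O)c1O | starting material
2 | prenyl bromide, 1-bromo-3-methylbut-2-ene | CC(C)=CCBr | starting material
3 | 1-[2,3-dihydroxy-4-(3-methylbut-2-en-1-yloxy)phenyl]ethanone | CC(=O)c1ccc(OCC=C(C)C)c(O)c1O | intermediate
4 | 4-acetyl-2,3-dihydroxy-6-(2-methylbut-3-en-2-yl)cyclohexa-2,4-dien-1-one (racemic, not isolated) | CC(=O)C1=CC(C(C)(C)C=C)C(=O)C(O)=C1O | intermediate
5 | 1-[2,3,4-trihydroxy-5-(2-methylbut-3-en-2-yl)phenyl]ethanone | CC(=O)c1cc(C(C)(C)C=C)c(O)c(O)c1O | intermediate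
6 | chloromethyl methyl ether | COCCl | starting material
7 | iodomethane | CI | starting material
8 | 1-[2-hydroxy-3,4-bis(methoxymethoxy)-5-(2-methylbut-3-en-2-yl)phenyl]ethanone (not isolated) | CC(=O)c1cc(C(C)(C)C=C)c(OCOC)c(OCOC)c1O | intermediate
9 | 1-[2-methoxy-3,4-bis(methoxymethoxy)-5-(2-methylbut-3-en-2-yl)phenyl]ethanone | CC(=O)c1cc(C(C)(C)C=C)c(OCOC)c(OCOC)c1OC | intermediate
10 | 2,4,6-triisopropylbenzenesulfonohydrazide | CC(C)c1cc(C(C)C)c(S(=O)(=O)NN)c(C(C)C)c1 | starting material
11 | N'-[(1E)-1-Ar-ethylidene]-2,4,6-triisopropylbenzenesulfonohydrazide | C/C(=N\NS(=O)(=O)c1c(C(C)C)cc(C(C)C)cc1C(C)C)c1cc(C(C)(C)C=C)c(OCOC)c(OCOC)c1OC | intermediate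
12 | 2,4-dihydroxybenzaldehyde | O=Cc1ccc(O)cc1O | starting material
13 | di-tert-butyl dicarbonate | CC(C)(C)OC(=O)OC(=O)OC(C)(C)C | starting material
14 | di-tert-butyl 4-formyl-1,3-phenylene bis(carbonate) | O=Cc1ccc(OC(=O)OC(C)(C)C)cc1OC(=O)OC(C)(C)C | intermediate
15 | di-tert-butyl 4-(hydroxymethyl)-1,3-phenylene bis(carbonate) | OCc1ccc(OC(=O)OC(C)(C)C)cc1OC(=O)OC(C)(C)C | intermediate
16 | (1-Ar-ethenyl)lithium (not isolated) | C=C([Li])c1cc(C(C)(C)C=C)c(OCOC)c(OCOC)c1OC | intermediate
17 | (1-Ar-ethenyl)magnesium bromide (not isolated) | C=C([Mg]Br)c1cc(C(C)(C)C=C)c(OCOC)c(OCOC)c1OC | intermediate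
18 | tert-butyl 4-methylidene-3-oxocyclohexa-1,5-dien-1-yl carbonate, ring A ortho-quinone methide (not isolated) | C=C1C=CC(OC(=O)OC(C)(C)C)=CC1=O | intermediate
19 | tert-butyl 3-hydroxy-4-(2-Ar-prop-2-en-1-yl)phenyl carbonate | C=C(Cc1ccc(OC(=O)OC(C)(C)C)cc1O)c1cc(C(C)(C)C=C)c(OCOC)c(OCOC)c1OC | intermediate
20 | 3-Ar-7-(tert-butoxycarbonyloxy)chroman-3-yl radical (not isolated) | C=CC(C)(C)c1cc([C]2COc3cc(OC(=O)OC(C)(C)C)ccc3C2)c(OC)c(OCOC)c1OCOC | intermediate
21 | tert-butyl (3R)-3-Ar-3,4-dihydro-2H-chromen-7-yl carbonate | C=CC(C)(C)c1cc([C@@H]2COc3cc(OC(=O)OC(C)(C)C)ccc3C2)c(OC)c(OCOC)c1OCOC | intermediate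
22 | (3R)-3-[3,4-dihydroxy-2-methoxy-5-(2-methylbut-3-en-2-yl)phenyl]-3,4-dihydro-2H-chromen-7-ol | C=CC(C)(C)c1cc([C@@H]2COc3cc(O)ccc3C2)c(OC)c(O)c1O | target

## Step count and risks
Total step count: 9. Longest linear sequence: 7 (steps 1, 2, 3, 4, 7, 8, 9).

**Step 8 (proposed new step).**
- Risks: low ee, because the two ring edges (O1–C2 and C4) are sterically similar.
- Risks: deprotonation of the radical cation at the doubly activated C4–H, and reversible thiyl addition to the vinyl group.
- Risks: acid-catalysed Markovnikov closure to a 2-methyl-2-aryl-dihydrobenzofuran.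
- The fallback sets out from 19 and comes back at 21.
- Known copper-catalysed enantioselective protoboration of 1,1-disubstituted aryl alkenes is used (CuCl, DTBM-SEGPHOS (the enantiomer that delivers 2R in F1) or a chiral N-heterocyclic carbene, NaOt-Bu, B2pin2, MeOH, THF). It puts boron on the terminal carbon and sets the benzylic centre.
- Boryl-copper prefers the aryl-conjugated alkene over the unactivated neopentyl vinyl group, so this gives tert-butyl 3-hydroxy-4-[(2R)-2-Ar-3-(4,4,5,5-tetramethyl-1,3,2-dioxaborolan-2-yl)propyl]phenyl carbonate F1.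
- H2O2 in pH 7 buffer gives tert-butyl 3-hydroxy-4-[(2R)-2-Ar-3-hydroxypropyl]phenyl carbonate F2.
- An intramolecular Mitsunobu etherification (PPh3, DIAD, THF, 0 °C) closes O1–C2 without touching C3 and gives 21.

**Step 7.**
- Risks: the hindered vinyl Grignard reagent may add more slowly than the quinone methide oligomerises, and the vinyl anion may be only partly formed.
- The fallback sets out from 9 and comes back at 19. It forms C4–C4a instead of C3–C4.
- 4-Bromoresorcinol is silylated (TBSCl, imidazole, DMF) to 1-bromo-2,4-bis(tert-butyldimethylsilyloxy)benzene F3.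
- Palladium-catalysed ketone α-arylation of 9 with it (Pd(OAc)2, XPhos, K3PO4, toluene, 90 °C) gives 1-Ar-2-[2,4-bis(tert-butyldimethylsilyloxy)phenyl]ethanone F4.
- Wittig methylenation (Ph3PCH3Br, KOt-Bu, THF) gives 2-Ar-3-[2,4-bis(tert-butyldimethylsilyloxy)phenyl]prop-1-ene F5.
- n-Bu4NF in THF gives 4-(2-Ar-prop-2-en-1-yl)benzene-1,3-diol F6.
- Boc2O 13 (1.0 equiv, DMAP, −20 °C) acylates the unhindered hydroxyl para to the benzylic carbon and gives 19.

**Step 2.**
- Risks: loss of the prenyl group, abnormal Claisen isomerisation to a 1,2-dimethylallyl group, or cyclisation to a trimethyldihydrobenzofuran at 190 °C.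
- The fallback sets out from 1 and comes back at 9, so no sigmatropic step is needed.
- MOMCl and K2CO3 in acetone give 1-[2-hydroxy-3,4-bis(methoxymethoxy)phenyl]ethanone F7.
- CH3I and K2CO3 at reflux give 1-[2-methoxy-3,4-bis(methoxymethoxy)phenyl]ethanone F8.
- NBS in MeCN at 0 °C brominates C5 (para to OMe, ortho to OMOM, meta to acetyl) and gives 1-[5-bromo-2-methoxy-3,4-bis(methoxymethoxy)phenyl]ethanone F9.
- The known ligand-controlled γ-selective Suzuki–Miyaura coupling with prenylboronic acid pinacol ester (Pd(OAc)2, bulky biaryl monophosphine, K3PO4, THF/H2O) installs the 1,1-dimethylallyl group and gives 9.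

## Further compounds
F1 | step 8 | tert-butyl 3-hydroxy-4-[(2R)-2-Ar-3-(4,4,5,5-tetramethyl-1,3,2-dioxaborolan-2-yl)propyl]phenyl carbonate | C=CC(C)(C)c1cc([C@H](CB2OC(C)(C)C(C)(C)O2)Cc2ccc(OC(=O)OC(C)(C)C)cc2O)c(OC)c(OCOC)c1OCOC
F2 | step 8 | tert-butyl 3-hydroxy-4-[(2R)-2-Ar-3-hydroxypropyl]phenyl carbonate | C=CC(C)(C)c1cc([C@H](CO)Cc2ccc(OC(=O)OC(C)(C)C)cc2O)c(OC)c(OCOC)c1OCOC
F3 | step 7 | 1-bromo-2,4-bis(tert-butyldimethylsilyloxy)benzene | Brc1ccc(O[Si](C)(C)C(C)(C)C)cc1O[Si](C)(C)C(C)(C)C
F4 | step 7 | 1-Ar-2-[2,4-bis(tert-butyldimethylsilyloxy)phenyl]ethanone | O=C(Cc1ccc(O[Si](C)(C)C(C)(C)C)cc1O[Si](C)(C)C(C)(C)C)c1cc(C(C)(C)C=C)c(OCOC)c(OCOC)c1OC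
F5 | step 7 | 2-Ar-3-[2,4-bis(tert-butyldimethylsilyloxy)phenyl]prop-1-ene | C=C(Cc1ccc(O[Si](C)(C)C(C)(C)C)cc1O[Si](C)(C)C(C)(C)C)c1cc(C(C)(C)C=C)c(OCOC)c(OCOC)c1OC
F6 | step 7 | 4-(2-Ar-prop-2-en-1-yl)benzene-1,3-diol | C=C(Cc1ccc(O)cc1O)c1cc(C(C)(C)C=C)c(OCOC)c(OCOC)c1OC
F7 | step 2 | 1-[2-hydroxy-3,4-bis(methoxymethoxy)phenyl]ethanone | CC(=O)c1ccc(OCOC)c(OCOC)c1O
F8 | step 2 | 1-[2-methoxy-3,4-bis(methoxymethoxy)phenyl]ethanone | CC(=O)c1ccc(OCOC)c(OCOC)c1OC
F9 | step 2 | 1-[5-bromo-2-methoxy-3,4-bis(methoxymethoxy)phenyl]ethanone | CC(=O)c1cc(Br)c(OCOC)c(OCOC)c1OC
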